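## The problem

The target 20 is a depsidone. Two benzene rings are joined by an aryl ester and a diaryl ether in a seven-membered 11H-dibenzo[b,e][1,4]dioxepin-11-one, and a 3-hydroxyphthalide (lactol) is fused to ring B at C-6/C-7 (depsidone numbering is used throughout). Ring B is fully substituted: ether oxygen at C-5a, lactol carbon at C-6, lactone carbonyl at C-7, hydroxyl at C-8, methyl at C-9 and ester oxygen at C-9a. Its three oxygens must therefore be told apart before the rings are joined.

The only stereocentre is the lactol carbon, (R). It is an acyl hemiacetal that equilibrates through the open formyl acid, and no other stereocentre exists to bias it. It has to be set by an external chiral catalyst at the very end and released under neutral conditions.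

The aryl ester of the seven-membered ring will not survive hydroxide, alkoxide or amines. The lactol will not survive base or reducing conditions. Ring B is a masked hydroquinone (C-5a oxygen para to C-8 oxygen) and must not be oxidised.

The feature that opens the key step lies in ring A. C-4a, which bears the bridging oxygen, sits between the hydroxyl carbon C-4 and the carbonyl-bearing C-11a. It is the ortho position of a guaiacol-type phenol whose other ortho carbon (C-3, methoxy) and para carbon (C-1, methyl) are blocked. In a ring-opened depside this carbon is a C–H, and the ester holds a ring B hydroxyl next to it, so the ether bond can be made last by removing two hydrogens.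

## Retrosynthesis

**Stereocentre (20 ⇐ 19 ⇐ 18).** The O–H of the lactol is traced back to the (R)-acetate 19, and 19 to the racemic lactol 18 by cutting the acetyl C–O bond. An acetate is configurationally stable where the free lactol is not, and the racemate interconverts through the open form, so a dynamic kinetic acylation can convert all of 18. The forward steps must acylate only the lactol hydroxyl and must later cleave the acyl C–O bond, not the bond at the stereocentre.

**Lactol and protecting groups (18 ⇐ 17 ⇐ 16).** Cutting the lactol C–O bond gives formyl acid 17. Masking its carboxyl as a tert-butyl ester and its C-8 hydroxyl as a methoxymethyl ether gives depsidone 16. Both groups fall with acid, the one reagent class the aryl ester tolerates, and the free formyl group of 16 is needed earlier for regiocontrol.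

**Seven-membered ring (16 ⇐ 15).** The bond between the bridging oxygen and ring A C-4a is cut, leaving depside 15 with a free ring B hydroxyl and a ring A C–H. Cutting the ester instead would leave a hindered diaryl ether to be made intermolecularly. Cutting the ether at the ring B carbon would require a ring B C–H and an extra ring A hydroxyl. The chosen cut removes the ring and the hardest bond at once and asks for an intramolecular dehydrogenative C–O coupling on the more electron-rich ring.

**Ester (15 ⇐ 14 ⇐ 5 + 13).** The depside ester is cut to acid 5 and catechol aldehyde 13; 14 is the silyl-protected coupling product. In 13 the hydroxyl next to the formyl group is chelated, so acylation, and any later acyl migration, should settle on the neighbouring oxygen. This is the oxygen that becomes the ester oxygen of the target.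

**Ring A acid (5 ⇐ 3 ⇐ 2 ⇐ 1).** The carboxyl C–C bond is cut to bromide 3, and the C–Br bond to silyl ether 2 of creosol 1. Bromination para to methoxy places the carboxyl meta to the hydroxyl, as required.

**Ring B (13 ⇐ 12 ⇐ 11 ⇐ 10 ⇐ 9 ⇐ 8 ⇐ 6).** The formyl C–C bond is cut to catechol 12, whose only free ring position is ortho to the hydroxyl that must end up chelated. The methoxymethyl group on the salicylate oxygen is traced through silylene 11 to silylene 10. The silylene is a temporary bridge over the catechol of triol ester 9, which is the only reliable way to tell the chelated hydroxyl from the other two. Ester 9 comes from acid 8, and the C-5 oxygen of 8 is cut back to commercial 2,4-dihydroxy-3-methylbenzoic acid 6 (persulfate hydroxylation para to the 2-hydroxyl).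

## Roads not taken

**Alternative 1:** Ring B is cut at the bond between its hydroxyl-bearing carbon and the future carboxyl-bearing carbon. In the forward step, heating cyclobutenone A2 would open the four-membered ring to a dienylketene, which closes by six-electron electrocyclisation and tautomerises to phenol A1.
- Merits: A1 arrives with the three ring B oxygens already different (free hydroxyl, methoxymethyl, benzyl) and the formyl carbon in place as an acetal. The chosen plan spends six steps (4 to 9), a transient silylene and a hindered formylation on the same result, so this road is better on that count.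
- Weak points: A1 still lacks the carboxyl, which must be introduced ortho to a crowded phenol. A2 needs several steps of squaric acid chemistry with a functionalised alkenyllithium. Neither ring-joining bond has been made, so an ether and an ester closure still follow.
- Comparison: the chosen plan offers a commercial ring B that already carries the carboxyl, and a shorter path to the tricycle.

**Alternative 2:** Three ring B bonds are cut. In the forward step [Rh(cod)2]BF4 with BINAP (monovalent rhodium) would join diyne A4 and siloxyalkyne A5 to give A3, forming ring B and the lactone ring together.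
- Merits: this is the most convergent road. The diaryl ether exists before ring B does, and no oxidation of a phenol is needed. In convergence it is better than the chosen plan.
- Weak points: the orientation of A5 in the insertion decides whether the methyl ends between two oxygens, and nothing secures it. Both alkynes are sensitive. The aryl–silicon bond of A3 must be turned into the C-8 hydroxyl on a crowded ring. The seven-membered lactone is still to be closed. A3 is racemic at the acetal carbon, so the stereochemical problem is unchanged.
- Comparison: the chosen plan places every ring B substituent by reactions of predictable regiochemistry.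

**Alternative 3:** The ester oxygen–ring B bond is cut. In the forward step acid would ionise spiro ketal A7 at the ketal C–O(acyl) bond; the carboxylate oxygen shifts to the neighbouring ring B CH, and proton loss gives depsidone A6.
- Merits: ring B needs one oxygen fewer at the outset, so no persulfate step is needed. The hydroquinone character of ring B, a liability in the chosen plan, is used productively. The migration terminus is the only CH. In these respects it is as good or better.
- Weak points: the diaryl ether must be made first by an Ullmann coupling of two hindered partners, followed by an oxidative dearomatisation. The cation can lose the aryloxy group or be hydrolysed to a quinone. A6 carries a benzyl ether and a methyl ester, whose removal (hydrogenolysis beside an aldehyde, hydrolysis beside the depsidone ester) is harsher than acid.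
- Comparison: the chosen plan makes the easy ester bond first and the hard ether bond intramolecularly, and all its deprotections are acidic or enzymatic.

Key step: step 12

Assumption: the lactol carbon of 20 epimerises by ring–chain tautomerism when acid or base is present, so (R) is fixed as the acetate 19 and released last under neutral, anhydrous conditions, in which 20 is taken to hold its configuration.

## Route

Step 1
Reactants: 1 creosol (2-methoxy-4-methylphenol)
Product: 2 tert-butyl(2-methoxy-4-methylphenoxy)dimethylsilane
Conditions: TBSCl, imidazole, DMF, rt
Reagents that add atoms: tert-butyldimethylsilyl chloride, CC(C)(C)[Si](C)(C)Cl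
Why: Standard phenol silylation; the silyl ether survives lithiation and esterification, is a weaker donor than methoxy (which steers step 2), and is later removed by fluoride without harm to an aryl ester.

Step 2
Reactants: 2 tert-butyl(2-methoxy-4-methylphenoxy)dimethylsilane
Product: 3 (5-bromo-2-methoxy-4-methylphenoxy)(tert-butyl)dimethylsilane
Conditions: NBS, MeCN, 0 °C to rt, dark
Reagents that add atoms: N-bromosuccinimide, O=C1CCC(=O)N1Br
Why: Electrophilic aromatic bromination; the position para to methoxy and ortho to methyl is the most activated, as in the bromination of 4-methylveratrole and of guaiacol esters.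

Step 3
Reactants: 3 (5-bromo-2-methoxy-4-methylphenoxy)(tert-butyl)dimethylsilane
Product: 5 5-[(tert-butyldimethylsilyl)oxy]-4-methoxy-2-methylbenzoic acid, via aryllithium 4 (not isolated)
Conditions: n-BuLi, THF, −78 °C; CO2; then 1 M HCl to pH 3, 0 °C
Reagents that add atoms: carbon dioxide, O=C=O
Why: Bromine–lithium exchange followed by carboxylation; lithium is meta to the silyloxy group, so no silyl migration to carbon is possible.

Step 4
Reactants: 6 2,4-dihydroxy-3-methylbenzoic acid
Product: 8 2,4,5-trihydroxy-3-methylbenzoic acid, via aryl sulfate 7 (not isolated)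
Conditions: K2S2O8, aq. NaOH, 10–20 °C; acidify and extract unchanged 6; then aq. HCl, 90 °C, N2
Reagents that add atoms: potassium persulfate, [K+].[K+].[O-]S(=O)(=O)OOS(=O)(=O)[O-]
Why: Elbs persulfate oxidation; the phenolate is attacked para to the 2-hydroxyl (C-5, the only free para position, since the 4-hydroxyl has the carboxyl para to it), and the aryl sulfate is hydrolysed by hot acid.

Step 5
Reactants: 8 2,4,5-trihydroxy-3-methylbenzoic acid
Product: 9 tert-butyl 2,4,5-trihydroxy-3-methylbenzoate
Conditions: tert-butyl 2,2,2-trichloroacetimidate, THF/cyclohexane, rt, N2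
Reagents that add atoms: tert-butyl 2,2,2-trichloroacetimidate, CC(C)(C)OC(=N)C(Cl)(Cl)Cl
Why: Uncatalysed imidate esterification; only the carboxylic acid is acidic enough to activate the imidate, so the phenols should stay free.

Step 6
Reactants: 9 tert-butyl 2,4,5-trihydroxy-3-methylbenzoate
Product: 10 tert-butyl 2,2-di-tert-butyl-6-hydroxy-7-methyl-1,3,2-benzodioxasilole-5-carboxylate
Conditions: tBu2Si(OTf)2, 2,6-lutidine, CH2Cl2, 0 °C
Reagents that add atoms: di-tert-butylsilyl bis(trifluoromethanesulfonate), CC(C)(C)[Si](OS(=O)(=O)C(F)(F)F)(OS(=O)(=O)C(F)(F)F)C(C)(C)C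
Why: Cyclic silylene protection of a 1,2-diol; only the two adjacent hydroxyls can bridge, which leaves the chelated salicylate hydroxyl as the single free one.

Step 7
Reactants: 10 tert-butyl 2,2-di-tert-butyl-6-hydroxy-7-methyl-1,3,2-benzodioxasilole-5-carboxylate
Product: 11 tert-butyl 2,2-di-tert-butyl-6-(methoxymethoxy)-7-methyl-1,3,2-benzodioxasilole-5-carboxylate
Conditions: NaH, MOMCl, THF/DMF, 0 °C to rt
Reagents that add atoms: chloromethyl methyl ether, COCCl
Why: Williamson-type acetal formation on the only free phenoxide; the hindered silylene and the tert-butyl ester should not be attacked.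

Step 8
Reactants: 11 tert-butyl 2,2-di-tert-butyl-6-(methoxymethoxy)-7-methyl-1,3,2-benzodioxasilole-5-carboxylate
Product: 12 tert-butyl 4,5-dihydroxy-2-(methoxymethoxy)-3-methylbenzoate
Conditions: HF·pyridine, pyridine, THF, 0 °C
Reagents that add atoms: none
Why: Fluoride cleavage of aryl silyl ethers; buffered HF leaves the acetal and the tert-butyl ester intact.

Step 9
Reactants: 12 tert-butyl 4,5-dihydroxy-2-(methoxymethoxy)-3-methylbenzoate
Product: 13 tert-butyl 2-formyl-3,4-dihydroxy-6-(methoxymethoxy)-5-methylbenzoate
Conditions: MgCl2, Et3N, paraformaldehyde, THF, reflux; cold aq. citric acid work-up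
Reagents that add atoms: paraformaldehyde (as formaldehyde), C=O
Why: Magnesium-mediated ortho-formylation of a phenol (Casnati–Skattebøl); the magnesium phenoxide delivers formaldehyde to the only free ring carbon, which is ortho to the 5-hydroxyl, and a second formaldehyde accepts hydride; the conditions are not acidic, so the acetal and ester survive.

Step 10
Reactants: 5 5-[(tert-butyldimethylsilyl)oxy]-4-methoxy-2-methylbenzoic acid; 13 tert-butyl 2-formyl-3,4-dihydroxy-6-(methoxymethoxy)-5-methylbenzoate
Product: 14 tert-butyl 4-({5-[(tert-butyldimethylsilyl)oxy]-4-methoxy-2-methylbenzoyl}oxy)-2-formyl-3-hydroxy-6-(methoxymethoxy)-5-methylbenzoate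
Conditions: DCC, DMAP (cat.), CH2Cl2, 0 °C to rt, 1.0 equiv of 5
Reagents that add atoms: none
Why: Steglich esterification, the usual depside coupling; the hydroxyl next to the formyl group is tied up in a chelate, so the other catechol hydroxyl is acylated, and acyl migration would lead to the same isomer because it keeps the chelate.

Step 11
Reactants: 14 tert-butyl 4-({5-[(tert-butyldimethylsilyl)oxy]-4-methoxy-2-methylbenzoyl}oxy)-2-formyl-3-hydroxy-6-(methoxymethoxy)-5-methylbenzoate
Product: 15 tert-butyl 2-formyl-3-hydroxy-4-[(5-hydroxy-4-methoxy-2-methylbenzoyl)oxy]-6-(methoxymethoxy)-5-methylbenzoate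
Conditions: HF·pyridine, pyridine, THF, 0 °C
Reagents that add atoms: none
Why: Fluoride cleavage of an aryl silyl ether under buffered, non-basic conditions, which avoids acyl migration and ester cleavage.

Step 12
Reactants: 15 tert-butyl 2-formyl-3-hydroxy-4-[(5-hydroxy-4-methoxy-2-methylbenzoyl)oxy]-6-(methoxymethoxy)-5-methylbenzoate
Product: 16 tert-butyl 6-formyl-4-hydroxy-3-methoxy-8-(methoxymethoxy)-1,9-dimethyl-11-oxo-11H-dibenzo[b,e][1,4]dioxepine-7-carboxylate
Conditions: graphite anode, Pt cathode, undivided cell, Bu4NBF4 (0.1 M), (CF3)2CHOH, 5 mM, constant current 2 mA cm−2, about 2.1 F mol−1, 20 °C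
Reagents that add atoms: none
Why: Anodic oxidation of the ring A guaiacol-type phenol gives the phenoxyl radical and, after a second electron, a phenoxonium ion stabilised by hexafluoroisopropanol; ring A is the most electron-rich site because ring B carries formyl, ester and acyloxy acceptors and its methoxymethoxy group is twisted out of conjugation by two ortho neighbours. Positive charge sits on the two ortho carbons and the para carbon, but the tethered nucleophile cannot reach the methoxy-bearing ortho carbon or the methyl-bearing para carbon, so the chelated ring B hydroxyl, held over the C–H carbon beside the ester, adds there. Loss of the proton from that carbon rearomatises ring A and leaves the diaryl ether. The seven-membered ring closes by intramolecular capture of the oxidised arene by oxygen, formally a 7-exo-trig addition to the dienone cation. The closest known reaction types are anodic dehydrogenative phenol coupling in fluorinated alcohols, anodic diaryl ether formation by O-attack on a phenoxonium ion, and the cyclisation of depsides to depsidones with chemical oxidants. No stereocentre is formed. The step needs oxidation of ring A before ring B and before the product, attack at the C–H ortho to the hydroxyl, and cyclisation over dimerisation; these rest on the substitution pattern of 15, the chelate that keeps the acyl group on the neighbouring oxygen, high dilution and a charge limited to about two faradays per mole. In an undivided cell the protons released at the anode are consumed at the cathode, so the acid-labile acetal and ester should survive.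

Step 13
Reactants: 16 tert-butyl 6-formyl-4-hydroxy-3-methoxy-8-(methoxymethoxy)-1,9-dimethyl-11-oxo-11H-dibenzo[b,e][1,4]dioxepine-7-carboxylate
Product: 18 racemic lactol (the C-7 carboxyl closed onto the C-6 formyl group as a 3-hydroxy-γ-lactone; 4,8-dihydroxy-3-methoxy-1,9-dimethyl depsidone), via formyl acid 17 (not isolated)
Conditions: TFA/CH2Cl2/H2O (10:10:1), 0 °C to rt
Reagents that add atoms: none
Why: Acidolysis of the tert-butyl ester and the methoxymethyl acetal; acid 17 adds to its ortho formyl group (ring–chain tautomerism of a 2-formylbenzoic acid) to give the five-membered lactol without stereocontrol, and the depsidone ester is stable to acid.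

Step 14
Reactants: 18 racemic lactol
Product: 19 (R)-acetate of the lactol (lactol hydroxyl acetylated, lactol carbon R)
Conditions: immobilised Burkholderia cepacia lipase, vinyl acetate, Et3N (0.1 equiv), MTBE/THF, 40 °C
Reagents that add atoms: vinyl acetate, CC(=O)OC=C
Why: Lipase-catalysed dynamic kinetic resolution of a cyclic acyl hemiacetal, as known for 5-hydroxyfuran-2(5H)-ones; the lactol enantiomers interconvert through 17 with base assistance while the acyl-enzyme acetylates one of them, and the empirical size rule for lipases (arene side large, ring-oxygen side medium) points to (R); the hindered and chelated phenols are poor acceptors for the acyl-enzyme.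

Step 15
Reactants: 19 (R)-acetate of the lactol
Product: 20 CNP0211607.1, the (R)-lactol
Conditions: immobilised Burkholderia cepacia lipase, 1-butanol, MTBE, 20 °C; filter, evaporate below 25 °C
Reagents that add atoms: none
Why: Lipase-catalysed alcoholysis, the reverse of step 14; the same enzyme accepts the same (R) substrate and cleaves the acyl C–O bond, so the configuration is retained and residual (S)-acetate stays behind; without acid, base or water, ring–chain racemisation should be slow.

## Compound list

1 | creosol (2-methoxy-4-methylphenol) | COc1cc(C)ccc1O | starting material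
2 | tert-butyl(2-methoxy-4-methylphenoxy)dimethylsilane | COc1cc(C)ccc1O[Si](C)(C)C(C)(C)C | intermediate
3 | (5-bromo-2-methoxy-4-methylphenoxy)(tert-butyl)dimethylsilane | COc1cc(C)c(Br)cc1O[Si](C)(C)C(C)(C)C | intermediate
4 | {5-[(tert-butyldimethylsilyl)oxy]-4-methoxy-2-methylphenyl}lithium | [Li]c1cc(O[Si](C)(C)C(C)(C)C)c(OC)cc1C | intermediate
5 | 5-[(tert-butyldimethylsilyl)oxy]-4-methoxy-2-methylbenzoic acid | COc1cc(C)c(cc1O[Si](C)(C)C(C)(C)C)C(=O)O | intermediate
6 | 2,4-dihydroxy-3-methylbenzoic acid | Cc1c(O)ccc(C(=O)O)c1O | starting material
7 | 5-carboxy-2,4-dihydroxy-3-methylphenyl hydrogen sulfate (present as its salt) | Cc1c(O)c(OS(=O)(=O)O)cc(C(=O)O)c1O | intermediate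
8 | 2,4,5-trihydroxy-3-methylbenzoic acid | Cc1c(O)c(O)cc(C(=O)O)c1O | intermediate
9 | tert-butyl 2,4,5-trihydroxy-3-methylbenzoate | Cc1c(O)c(O)cc(C(=O)OC(C)(C)C)c1O | intermediate
10 | tert-butyl 2,2-di-tert-butyl-6-hydroxy-7-methyl-1,3,2-benzodioxasilole-5-carboxylate | Cc1c(O)c(C(=O)OC(C)(C)C)cc2O[Si](C(C)(C)C)(C(C)(C)C)Oc12 | intermediate
11 | tert-butyl 2,2-di-tert-butyl-6-(methoxymethoxy)-7-methyl-1,3,2-benzodioxasilole-5-carboxylate | COCOc1c(C)c2O[Si](C(C)(C)C)(C(C)(C)C)Oc2cc1C(=O)OC(C)(C)C | intermediate
12 | tert-butyl 4,5-dihydroxy-2-(methoxymethoxy)-3-methylbenzoate | COCOc1c(C)c(O)c(O)cc1C(=O)OC(C)(C)C | intermediate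
13 | tert-butyl 2-formyl-3,4-dihydroxy-6-(methoxymethoxy)-5-methylbenzoate | COCOc1c(C)c(O)c(O)c(C=O)c1C(=O)OC(C)(C)C | intermediate
14 | tert-butyl 4-({5-[(tert-butyldimethylsilyl)oxy]-4-methoxy-2-methylbenzoyl}oxy)-2-formyl-3-hydroxy-6-(methoxymethoxy)-5-methylbenzoate | COc1cc(C)c(cc1O[Si](C)(C)C(C)(C)C)C(=O)Oc1c(C)c(OCOC)c(C(=O)OC(C)(C)C)c(C=O)c1O | intermediate
15 | tert-butyl 2-formyl-3-hydroxy-4-[(5-hydroxy-4-methoxy-2-methylbenzoyl)oxy]-6-(methoxymethoxy)-5-methylbenzoate | COc1cc(C)c(cc1O)C(=O)Oc1c(C)c(OCOC)c(C(=O)OC(C)(C)C)c(C=O)c1O | intermediate
16 | tert-butyl 6-formyl-4-hydroxy-3-methoxy-8-(methoxymethoxy)-1,9-dimethyl-11-oxo-11H-dibenzo[b,e][1,4]dioxepine-7-carboxylate | COc1cc(C)c2c(c1O)Oc1c(c(C)c(OCOC)c(C(=O)OC(C)(C)C)c1C=O)OC2=O | intermediate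
17 | 6-formyl-4,8-dihydroxy-3-methoxy-1,9-dimethyl-11-oxo-11H-dibenzo[b,e][1,4]dioxepine-7-carboxylic acid | COc1cc(C)c2c(c1O)Oc1c(c(C)c(O)c(C(=O)O)c1C=O)OC2=O | intermediate
18 | racemic lactol (3-hydroxy-γ-lactone fused at C-6/C-7 of the 4,8-dihydroxy-3-methoxy-1,9-dimethyl depsidone) | COc1cc(C)c2c(c1O)Oc1c(c(C)c(O)c3c1C(O)OC3=O)OC2=O | intermediate
19 | (R)-acetate of the lactol | COc1cc(C)c2c(c1O)Oc1c(c(C)c(O)c3c1[C@H](OC(C)=O)OC3=O)OC2=O | intermediate
20 | CNP0211607.1, (R)-lactol | COc1cc(C)c2c(c1O)Oc1c(c(C)c(O)c3c1[C@H](O)OC3=O)OC2=O | target

## Step count and risks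

Total: 15 steps. Longest linear sequence: 12 steps (steps 4 to 15, from 6); the ring A branch (steps 1 to 3) joins at step 10.

**Step 12 (key step).**
- What may go wrong: over-oxidation of the product, whose ring A phenol is richer than that of 15; loss of a proton from the para methyl of the phenoxonium ion, giving a quinone methide and benzylic solvent adducts; intermolecular coupling; acid-induced loss of the methoxymethyl group at the anode, followed by oxidation of ring B to a quinone. The electrochemical execution on a depside is an extrapolation from the precedents named in the step.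
- Fallback: from 15, N-bromosuccinimide (MeCN, 0 °C) should brominate ring A at the only position ortho to its free hydroxyl, the carbon between the hydroxyl and the carbonyl-bearing carbon (as in the bromination of isovanillin; ring B has no free position). This gives tert-butyl 4-[(2-bromo-3-hydroxy-4-methoxy-6-methylbenzoyl)oxy]-2-formyl-3-hydroxy-6-(methoxymethoxy)-5-methylbenzoate F1. Intramolecular Ullmann etherification (CuI, N,N-dimethylglycine, K3PO4, dioxane, 90 °C) would then close the ring and rejoin the route at 16.

**Step 9.**
- What may go wrong: slow formylation at a carbon flanked by the tert-butyl ester; lactonisation of the intermediate benzylic alkoxide onto the ester to give a phthalide; sequestration of magnesium by the catechol.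
- Fallback: from 12, N-bromosuccinimide should brominate the same carbon to give tert-butyl 2-bromo-3,4-dihydroxy-6-(methoxymethoxy)-5-methylbenzoate F2. Re-bridging the catechol with tBu2Si(OTf)2 and 2,6-lutidine gives tert-butyl 4-bromo-2,2-di-tert-butyl-6-(methoxymethoxy)-7-methyl-1,3,2-benzodioxasilole-5-carboxylate F3. Bromine–lithium exchange (n-BuLi, THF, −100 °C) and DMF give tert-butyl 2,2-di-tert-butyl-4-formyl-6-(methoxymethoxy)-7-methyl-1,3,2-benzodioxasilole-5-carboxylate F4, and HF·pyridine returns to the route at 13.

**Step 4.**
- What may go wrong: low conversion, further oxidation of the hydroxyhydroquinone product in alkali, and decarboxylation during the hot acid hydrolysis of the sulfate.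
- Fallback: from 6, esterification with tert-butyl 2,2,2-trichloroacetimidate gives tert-butyl 2,4-dihydroxy-3-methylbenzoate F5. Magnesium-mediated formylation (MgCl2, Et3N, paraformaldehyde) ortho to the 4-hydroxyl gives tert-butyl 5-formyl-2,4-dihydroxy-3-methylbenzoate F6. Dakin oxidation (H2O2, aq. NaOH, THF, 0 °C, N2) replaces the formyl group by hydroxyl and rejoins the route at 9.

**Step 14.**
- What may go wrong: poor fit of the bulky tetracycle in the enzyme, so that turnover is slow or the enantiomer preference is low or opposite to the size rule; racemisation of the unreacted lactol that is too slow to keep up.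
- Fallback: from 18, acylative dynamic kinetic resolution with a chiral isothiourea acyl-transfer catalyst (benzotetramisole, the antipode that gives R; Ac2O, iPr2NEt, toluene, −20 °C) would give 19 directly. Any phenol acetylated on the way would be cleaved in step 15.

**Step 15.**
- What may go wrong: erosion of configuration by ring–chain tautomerism during alcoholysis or isolation, catalysed by the two phenols of the product; slow cleavage at the hindered acylal.
- Fallback: from 18, direct separation of the enantiomers by preparative supercritical-fluid chromatography on a chiral stationary phase with a neutral eluent would give 20 without passing through an acetate. The unwanted enantiomer would be racemised with a trace of base and recycled.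

## Further compounds

F1 | step 12 | tert-butyl 4-[(2-bromo-3-hydroxy-4-methoxy-6-methylbenzoyl)oxy]-2-formyl-3-hydroxy-6-(methoxymethoxy)-5-methylbenzoate | COc1cc(C)c(C(=O)Oc2c(C)c(OCOC)c(C(=O)OC(C)(C)C)c(C=O)c2O)c(Br)c1O
F2 | step 9 | tert-butyl 2-bromo-3,4-dihydroxy-6-(methoxymethoxy)-5-methylbenzoate | COCOc1c(C)c(O)c(O)c(Br)c1C(=O)OC(C)(C)C
F3 | step 9 | tert-butyl 4-bromo-2,2-di-tert-butyl-6-(methoxymethoxy)-7-methyl-1,3,2-benzodioxasilole-5-carboxylate | COCOc1c(C)c2O[Si](C(C)(C)C)(C(C)(C)C)Oc2c(Br)c1C(=O)OC(C)(C)C
F4 | step 9 | tert-butyl 2,2-di-tert-butyl-4-formyl-6-(methoxymethoxy)-7-methyl-1,3,2-benzodioxasilole-5-carboxylate | COCOc1c(C)c2O[Si](C(C)(C)C)(C(C)(C)C)Oc2c(C=O)c1C(=O)OC(C)(C)C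
F5 | step 4 | tert-butyl 2,4-dihydroxy-3-methylbenzoate | Cc1c(O)ccc(C(=O)OC(C)(C)C)c1O
F6 | step 4 | tert-butyl 5-formyl-2,4-dihydroxy-3-methylbenzoate | Cc1c(O)c(C=O)cc(C(=O)OC(C)(C)C)c1O
F0 | step 14 | none | none
F0 | step 15 | none | none
A1 | alternative 1 | 3-(benzyloxy)-5-(diethoxymethyl)-4-(methoxymethoxy)-2-methylphenol | Cc1c(O)cc(C(OCC)OCC)c(OCOC)c1OCc1ccccc1
A2 | alternative 1 | 3-(benzyloxy)-4-(3,3-diethoxyprop-1-en-2-yl)-4-(methoxymethoxy)-2-methylcyclobut-2-en-1-one (racemic) | O=C1C(C)=C(OCc2ccccc2)C1(OCOC)C(=C)C(OCC)OCC
A3 | alternative 2 | tert-butyl 4-methoxy-3-(methoxymethoxy)-6-methyl-2-{[3-methoxy-6-methyl-1-oxo-5-(triisopropylsiloxy)-7-(trimethylsilyl)-1,3-dihydroisobenzofuran-4-yl]oxy}benzoate (racemic at the acetal carbon) | COc1cc(C)c(C(=O)OC(C)(C)C)c(Oc2c(O[Si](C(C)C)(C(C)C)C(C)C)c(C)c([Si](C)(C)C)c3c2C(OC)OC3=O)c1OCOC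
A4 | alternative 2 | tert-butyl 4-methoxy-2-[(3-methoxy-3-{[3-(trimethylsilyl)prop-2-ynoyl]oxy}prop-1-yn-1-yl)oxy]-3-(methoxymethoxy)-6-methylbenzoate (racemic) | COc1cc(C)c(C(=O)OC(C)(C)C)c(OC#CC(OC)OC(=O)C#C[Si](C)(C)C)c1OCOC
A5 | alternative 2 | triisopropyl(prop-1-yn-1-yloxy)silane | CC#CO[Si](C(C)C)(C(C)C)C(C)C
A6 | alternative 3 | methyl 4-(benzyloxy)-6-formyl-8-hydroxy-3-methoxy-1,9-dimethyl-11-oxo-11H-dibenzo[b,e][1,4]dioxepine-7-carboxylate | COc1cc(C)c2c(c1OCc1ccccc1)Oc1c(c(C)c(O)c(C(=O)OC)c1C=O)OC2=O
A7 | alternative 3 | methyl 8-(benzyloxy)-2'-formyl-7-methoxy-5,5'-dimethyl-4,4'-dioxo-4H-spiro[1,3-benzodioxine-2,1'-cyclohexa-2,5-diene]-3'-carboxylate | COc1cc(C)c2c(c1OCc1ccccc1)OC1(OC2=O)C=C(C)C(=O)C(C(=O)OC)=C1C=O
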